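## Analysis of the target

Target 29 is a germacranolide. Its ten-membered carbocycle (C1–C10) is fused at C6/C7 to an α,β-unsaturated γ-lactone (O–C6, C7=C11, C12=O) that carries an acetoxymethyl group (C13) on C11; C8 bears a 3-methylbut-2-enoate, and the ring holds two cis-configured trisubstituted epoxides, C1–C10 (methyl C14) and C4–C5 (methyl C15). The six stereocentres are (1S,4S,5R,6R,8R,10R): C4–C5–C6 is a contiguous triad with a cis-epoxide (C3 and C6 on the same side of the oxirane) and an erythro relation between the C5–O and C6–O bonds. Formally, the 4,5-epoxide oxygen, the lactone oxygen at C6 and the ester oxygen at C8 lie on one face of the ring, and the 1,10-epoxide oxygen on the other. The sensitive groups are the two epoxides (acid, transannular attack), the C6–H (γ to the lactone carbonyl, with the C4–C5 epoxide β,γ to it, so base opens the epoxide), the allylic acetate on a Michael acceptor, and the senecioate (deconjugation). The synthesis is hard because of the medium ring and because the erythro cis-epoxy carbinol C4–C6 is not reachable by hydroxyl-directed epoxidation of a C4=C5 allylic alcohol: C4 always carries a substituent cis to the carbinol, and allylic 1,3-strain then steers such epoxidations to the threo isomer. The strategy rests on C4: it is a methyl-bearing tertiary C–O centre identical to the carbinol carbon of (S)-linalool 1, its oxygen is the oxygen of the C4–C5 oxirane, and the C5–O bond of that oxirane is anti to the C6–O bond, which is exactly the pattern produced when a trans C5–C6 epoxide migrates to a C4 alkoxide.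

## Retrosynthetic reasoning

**29 back to 25 (ester groups, C13 oxygen, C1–C10 epoxide).** The acetate on C13 makes C11 an SN2′ acceptor, so it is put on last, from alcohol 27 with anhydride 28. The C13 oxygen travels as a 4-methoxybenzyl ether (26) because that group survives strong base, triflation and chromium reagents and comes off oxidatively at neutral pH. The C1–C10 epoxide is cut back to the Z-alkene of 25; peracid epoxidation is stereospecific for the cis-epoxide and only has to choose among three alkenes, two of which are conjugated and inert.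

**25 back to 22 (ring bond C7–C8, ester C8–O).** The senecioate comes from alcohol 23 and acid chloride 24. The ring is opened at C7–C8 because this places the new carbinol exactly where the ester sits, and because C7 is the β-carbon of the butenolide and is available as an enol triflate. The forward reaction is a chromium/nickel-mediated alkenyl–aldehyde coupling of triflate aldehyde 22, which tolerates esters, lactone and epoxide and has to close a ten-membered ring and set C8.

**22 back to 18 (butenolide bonds C11–C7 and O–C12).** The enol triflate 20 comes from tetronic acid 19, and 19 from a Dieckmann closure of the C6 ester 18: the acyl group on the C6 oxygen supplies C12, C11 and C13, and its enolate attacks the C7 ester. This uses the C7 carboxyl carbon that the glycidate already carries, so no carbon has to be added at C7. The C8 oxygen is carried as a silyl ether through the base and triflation steps (20, 21).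

**18 back to 11 (arm C8–C10: C1=C10, C10–C9, C8–O).** The Z-trisubstituted alkene is made from the C1 aldehyde 11 by a Z-selective iodo-olefination with the ylide from 12 (iodide 13). The iodine sits cis to C2, where C9 must go; a Stille coupling with 14 gives diene 15 with retention, and hydroboration of its terminal alkene gives the C8 alcohol 17. A Z-selective phosphonate olefination was weighed for this bond, but it would leave an ester carbon at C9 that has to be reduced and extended by one carbon with hydride reagents, which the C7 ester does not survive.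

**11 back to 8 (C6–O acyl bond, C1 oxidation level).** Esterification of 8 with acid 9 gives 10; the acyl group is needed for the Dieckmann step and meanwhile protects the C6 hydroxyl. The C1 aldehyde is released from the primary silyl ether of 10 by direct oxidation, so that a free C1 hydroxyl never sits next to the C4–C5 epoxide.

**8 back to 7 (O–C5 bond of the C4–C5 oxirane; the key step).** The cis-epoxy α-hydroxy ester 8 is the epoxide-migration isomer of trans-glycidic ester 7. The cut gives a precursor whose three stereocentres are easy to set (one from 1, two by epoxidation of an E-enoate) and turns the difficult erythro triad into a stereospecific intramolecular displacement.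

**7 back to 4 and 5 (epoxide C–O bonds, alkene C5=C6).** The trans-epoxide comes from a reagent-controlled nucleophilic epoxidation of E-enoate 6, and 6 from cross-metathesis of the vinyl carbinol 4 with methyl acrylate 5, which adds C6 and C7 in one step.

**4 back to 1 (cleavage at C1).** Cross-metathesis cannot be run on 1 itself: its 1,6-diene would close to a five-membered carbocycle by ring-closing metathesis faster than it would couple with 5. The trisubstituted alkene has to be cleaved to reach C1 in any case, so it is ozonised first (diol 3) and C1 is carried as the triethylsilyl ether 4.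

## Alternatives that were turned down

**Alternative 1:** The disconnection is the C8–C9 bond, formed by a two-carbon ring expansion. In the forward direction the potassium alkoxide of the eight-membered divinyl carbinol A1 undergoes an alkoxide-accelerated 1,3-shift of the allylic ring carbon C9 from the carbinol carbon C6 to the end of the vinyl group (C8), giving the ten-membered dienone A2 with its ketone at C6.
- For: A1 is a few steps from a cheap C10 hydrocarbon; the medium ring is formed by rearrangement and not by an end-to-end cyclisation; both Z-trisubstituted alkenes (the future epoxides) are already in place with ring-enforced geometry.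
- Against: A2 is achiral and oxygenated only at C6. All six stereocentres, the C8 oxygen (β to the ketone and not directly addressable) and C11–C13 would have to be added on a flexible ring, and the erythro epoxy carbinol problem at C4–C6 remains. The 1,3-shift also competes with a 3,3-shift, which for A1 gives an isomeric eight-membered ketone, and its fragmentation–recombination character puts the alkene geometry at risk.
- Comparison: on ring construction and step count to the carbocycle this alternative is clearly stronger. The chosen route offers instead absolute configuration from 1 and a stereospecific C5/C6 relationship.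

**Alternative 2:** The disconnection is the four C–O bonds of both epoxides, made at the outset. Sharpless asymmetric epoxidation of both Z-allylic alcohol units of the achiral diene diol A3 gives the bis-epoxy diol A4, with C10, C1, C4 and C5 as in the target.
- For: four stereocentres are set in one reagent-controlled operation, with enantiomeric enrichment through the double epoxidation. The C1–C10 epoxide does not depend on a ring conformation; on this point it is stronger than the chosen route, which relies on the facial bias of the macrocycle in step 18.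
- Against: Z-allylic alcohols are the slowest and least selective substrates of that reaction, and the two primary hydroxyls of A4 must be differentiated. C6 is still a CH2OH carbon: the C6–C7 bond and the C6 stereocentre would come from addition to an epoxy aldehyde, with only moderate and not necessarily erythro control. C9 needs a one-carbon extension next to a quaternary epoxide carbon, and both acid-labile epoxides must survive every chain-extension and ring-closure step.
- Comparison: the chosen route carries only one epoxide through the C–C bond formations, has C7 attached from the start, and fixes C6 stereospecifically.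

**Alternative 3:** The disconnection is the C4=C5 double bond, formed with ring contraction. Under basic Ramberg–Bäcklund conditions the eleven-membered α-chlorosulfone A5 is deprotonated at C4, the carbanion displaces chloride at C5, and extrusion of the sulfonyl bridge from the episulfone gives the (4Z)-cyclodecene A6, which carries the 1,10-epoxide, an exocyclic methylene on C7 and silyl ethers at C6 and C8.
- For: closing an eleven-membered ring through C–S bonds is easier than closing a ten-membered carbocycle, and the contraction is a dependable way to strained Z-cycloalkenes. On ring closure it is at least as strong as the chromium-mediated closure used here.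
- Against: A5 needs four stereocentres and a long linear preparation, and the base acts next to an epoxide and allylic silyl ethers. After contraction the C4=C5 alkene must still be epoxidised erythro to C6, where a hydroxyl-directed epoxidation is expected to give threo, so the central stereochemical problem returns late. The butenolide carbons C12 and C13 are also still missing.
- Comparison: the chosen route solves the C4–C6 triad early and stereospecifically and pays for it with a harder ring closure.

Key step: step 5

Assumptions: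
- (S)-(+)-Linalool 1 of high enantiomeric purity and acid 9 are taken as purchasable.
- The (R)-enantiomer of the biphenyldiol ligand in step 4 is assumed to give the (2S,3S)-epoxide 7; if the sense is the reverse, the (S)-ligand is used.
- Atom labels C1–C15 follow germacrane numbering in all intermediates.

## Route

Step 1
Reactants: 1 (S)-linalool, (3S)-3,7-dimethylocta-1,6-dien-3-ol
Product: 3 (4S)-4-methylhex-5-ene-1,4-diol, via hydroxy aldehyde 2 (not isolated)
Conditions: O3 (Sudan Red 7B end point), CH2Cl2/MeOH 4:1, −78 °C; then NaBH4, −78 → 0 °C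
Reagents that add atoms: ozone, [O-][O+]=O
Why: Chemoselective ozonolysis with reductive work-up: ozone attacks the electron-rich trisubstituted alkene much faster than the vinyl group, which is deactivated by the allylic oxygen and shielded by the quaternary carbon, and the dye marks the end point. Borohydride reduces aldehyde 2 (otherwise a lactol) to the diol; the C4 stereocentre is not touched.

Step 2
Reactants: 3 (4S)-4-methylhex-5-ene-1,4-diol
Product: 4 (3S)-3-methyl-6-(triethylsilyloxy)hex-1-en-3-ol
Conditions: TESCl (1.05 equiv), imidazole, CH2Cl2, −20 °C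
Reagents that add atoms: chlorotriethylsilane, CC[Si](Cl)(CC)CC
Why: Silylation is selective for the primary over the tertiary hydroxyl. The tertiary allylic alcohol stays free, as needed for the metathesis and later as the Payne nucleophile.

Step 3
Reactants: 4 (3S)-3-methyl-6-(triethylsilyloxy)hex-1-en-3-ol; 5 methyl acrylate
Product: 6 methyl (2E,4S)-4-hydroxy-4-methyl-7-(triethylsilyloxy)hept-2-enoate
Conditions: 5 (5 equiv), second-generation Hoveyda–Grubbs catalyst (5 mol%), CH2Cl2, 40 °C
Reagents that add atoms: none
Why: Olefin cross-metathesis of an unprotected tertiary allylic alcohol with an acrylate: neither partner homodimerises readily, excess acrylate drives the coupling, and the E-enoate is the thermodynamic product. With the trisubstituted alkene already removed, no ring-closing metathesis can compete.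

Step 4
Reactants: 6 methyl (2E,4S)-4-hydroxy-4-methyl-7-(triethylsilyloxy)hept-2-enoate
Product: 7 methyl (2S,3S)-3-[(2S)-2-hydroxy-5-(triethylsilyloxy)pentan-2-yl]oxirane-2-carboxylate
Conditions: Y(OiPr)3 / (R)-6,6'-[oxybis(ethane-2,1-diyloxy)]biphenyl-2,2'-diol / Ph3As=O (1:1:1, 10 mol%), tBuOOH (decane), 4 Å MS, THF, rt
Reagents that add atoms: tert-butyl hydroperoxide, CC(C)(C)OO
Why: Catalytic asymmetric nucleophilic (Weitz–Scheffer) epoxidation with the rare-earth alkoxide system developed for α,β-unsaturated esters: the yttrium-bound peroxide adds to C5 and the enolate closes to the trans-epoxide. The chiral ligand selects the face and sets C5 and C6 (both S in 7); the C4 centre, with methyl and methylene of similar size, has little bias of its own.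

Step 5
Reactants: 7 methyl (2S,3S)-3-[(2S)-2-hydroxy-5-(triethylsilyloxy)pentan-2-yl]oxirane-2-carboxylate
Product: 8 methyl (2S)-2-hydroxy-2-{(2R,3S)-3-methyl-3-[3-(triethylsilyloxy)propyl]oxiran-2-yl}acetate
Conditions: KOtBu (1.0 equiv), THF, −40 → −10 °C; AcOH, −40 °C
Reagents that add atoms: none
Why: KOtBu deprotonates the tertiary C4 hydroxyl, and the alkoxide attacks C5 from the side opposite the C5–O bond of the glycidate (intramolecular SN2), which forms the O–C5 bond, closes the new C4–C5 oxirane and releases the C6 oxygen as the alkoxide of an α-hydroxy ester. The closest known reaction type is the Payne rearrangement of 2,3-epoxy alcohols under aprotic conditions, here with the epoxide of a glycidic ester migrating. The one ring formed, the trisubstituted oxirane, closes in the 3-exo-tet mode. The only stereocentre that changes is C5: it is inverted by the backside attack and so is fixed by the epoxide configuration set in step 4, while C4 and C6 keep their bonds, so the trans-epoxide gives the cis-epoxide (C3 and C6 on the same side) with the erythro carbinol. The step needs the equilibrium on the product side and an intact ester: the product has the more substituted epoxide and the less basic, ester-stabilised secondary alkoxide, C5 (remote from the ester) is the normal site of nucleophilic opening of glycidates, and the trans geometry keeps the C4 oxygen away from the ester carbonyl so no lactone can form. The oxirane C–H of 7 is not acidic, the C6–H of the product is shielded by the adjacent alkoxide, and the cold acetic acid quench keeps the β,γ-epoxy ester from base during work-up.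

Step 6
Reactants: 8 methyl (2S)-2-hydroxy-2-{(2R,3S)-3-methyl-3-[3-(triethylsilyloxy)propyl]oxiran-2-yl}acetate; 9 3-[(4-methoxyphenyl)methoxy]propanoic acid
Product: 10 methyl (2S)-2-{3-[(4-methoxyphenyl)methoxy]propanoyloxy}-2-{(2R,3S)-3-methyl-3-[3-(triethylsilyloxy)propyl]oxiran-2-yl}acetate
Conditions: DCC, DMAP (10 mol%), CH2Cl2, 0 °C → rt
Reagents that add atoms: none
Why: Steglich esterification under neutral conditions that leave the epoxide and the methyl ester alone. The new ester brings C12, C11 and C13 and blocks the C6 hydroxyl while the C8–C10 arm is built.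

Step 7
Reactants: 10 methyl (2S)-2-{3-[(4-methoxyphenyl)methoxy]propanoyloxy}-2-{(2R,3S)-3-methyl-3-[3-(triethylsilyloxy)propyl]oxiran-2-yl}acetate
Product: 11 methyl (2S)-2-{3-[(4-methoxyphenyl)methoxy]propanoyloxy}-2-[(2R,3S)-3-methyl-3-(3-oxopropyl)oxiran-2-yl]acetate
Conditions: (COCl)2, DMSO, CH2Cl2, −78 → −30 °C; Et3N, −78 → 0 °C
Reagents that add atoms: none
Why: Swern oxidation applied directly to a primary triethylsilyl ether: the chlorosulfonium reagent cleaves the O–Si bond and the alkoxysulfonium salt collapses to the aldehyde. No free C1 hydroxyl is formed, which would open the C4–C5 epoxide in a 5-exo mode.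

Step 8
Reactants: 11 methyl (2S)-2-{3-[(4-methoxyphenyl)methoxy]propanoyloxy}-2-[(2R,3S)-3-methyl-3-(3-oxopropyl)oxiran-2-yl]acetate; 12 ethyl(triphenyl)phosphonium iodide
Product: 13 methyl (2S)-2-{(2R,3S)-3-[(3Z)-4-iodopent-3-en-1-yl]-3-methyloxiran-2-yl}-2-{3-[(4-methoxyphenyl)methoxy]propanoyloxy}acetate
Conditions: 12, n-BuLi, THF, 0 °C; I2, −78 °C; NaHMDS, −78 °C; then 11, −78 → −20 °C
Reagents that add atoms: iodine, II
Why: Wittig olefination with the α-iodoethylidene ylide (Stork–Zhao type): kinetically controlled cycloaddition of the non-stabilised ylide gives the (Z)-iodoalkene with iodine cis to the chain. The aldehyde consumes the ylide at −78 °C before it can act as a base on the esters.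

Step 9
Reactants: 13 methyl (2S)-2-{(2R,3S)-3-[(3Z)-4-iodopent-3-en-1-yl]-3-methyloxiran-2-yl}-2-{3-[(4-methoxyphenyl)methoxy]propanoyloxy}acetate; 14 tributyl(ethenyl)stannane
Product: 15 methyl (2S)-2-{3-[(4-methoxyphenyl)methoxy]propanoyloxy}-2-{(2R,3S)-3-methyl-3-[(3Z)-4-methylhexa-3,5-dien-1-yl]oxiran-2-yl}acetate
Conditions: Pd2(dba)3 (5 mol%), AsPh3 (20 mol%), CuI (10 mol%), DMF, rt
Reagents that add atoms: none
Why: Stille coupling: oxidative addition of zerovalent palladium to the alkenyl iodide, transmetalation from tin and reductive elimination form C10–C9 with retention of the Z geometry. The neutral conditions at room temperature spare the esters and the epoxide.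

Step 10
Reactants: 15 methyl (2S)-2-{3-[(4-methoxyphenyl)methoxy]propanoyloxy}-2-{(2R,3S)-3-methyl-3-[(3Z)-4-methylhexa-3,5-dien-1-yl]oxiran-2-yl}acetate
Product: 17 methyl (2S)-2-{(2R,3S)-3-[(3Z)-6-hydroxy-4-methylhex-3-en-1-yl]-3-methyloxiran-2-yl}-2-{3-[(4-methoxyphenyl)methoxy]propanoyloxy}acetate, via alkylborane 16 (not isolated)
Conditions: 9-BBN (1.3 equiv), THF, 0 °C → rt; then NaBO3·4H2O, THF/H2O, 0 °C → rt
Reagents that add atoms: 9-borabicyclo[3.3.1]nonane, B1C2CCCC1CCC2 (its boron stays only in 16); sodium perborate, [Na+].[Na+].O[B-]1(O)OO[B-](O)(O)OO1 (oxygen on C8)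
Why: Hydroboration–oxidation: the bulky borane adds only to the terminal monosubstituted alkene of the diene with boron on C8, leaving the trisubstituted alkene, the esters and the epoxide. The mild perborate oxidation gives the homoallylic alcohol with the Z geometry intact.

Step 11
Reactants: 17 methyl (2S)-2-{(2R,3S)-3-[(3Z)-6-hydroxy-4-methylhex-3-en-1-yl]-3-methyloxiran-2-yl}-2-{3-[(4-methoxyphenyl)methoxy]propanoyloxy}acetate
Product: 18 methyl (2S)-2-{3-[(4-methoxyphenyl)methoxy]propanoyloxy}-2-{(2R,3S)-3-methyl-3-[(3Z)-4-methyl-6-(triethylsilyloxy)hex-3-en-1-yl]oxiran-2-yl}acetate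
Conditions: TESCl, imidazole, CH2Cl2, 0 °C
Reagents that add atoms: chlorotriethylsilane, CC[Si](Cl)(CC)CC
Why: Silylation of the primary alcohol, so that the C8 oxygen neither consumes base in the Dieckmann step nor is triflated in step 13.

Step 12
Reactants: 18 methyl (2S)-2-{3-[(4-methoxyphenyl)methoxy]propanoyloxy}-2-{(2R,3S)-3-methyl-3-[(3Z)-4-methyl-6-(triethylsilyloxy)hex-3-en-1-yl]oxiran-2-yl}acetate
Product: 19 (5S)-4-hydroxy-3-{[(4-methoxyphenyl)methoxy]methyl}-5-{(2R,3S)-3-methyl-3-[(3Z)-4-methyl-6-(triethylsilyloxy)hex-3-en-1-yl]oxiran-2-yl}furan-2(5H)-one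
Conditions: LiHMDS (2.2 equiv), THF, −78 → −30 °C; aq. NaH2PO4/citric acid (pH 3), 0 °C; crude product used at once
Reagents that add atoms: none
Why: Dieckmann (intramolecular Claisen) closure of an α-acyloxy ester to a tetronic acid: kinetic deprotonation at the unhindered acyl methylene C11, 5-exo-trig attack on the C7 ester and loss of methoxide give the tetronate, which is no longer acidic at C6. Closures of this kind on O-acyl α-hydroxy esters keep the carbinol configuration, which shows that the hindered C6–H is not removed; this matters here because a C6 enolate would open the epoxide. Compound 19 is taken on directly because its acidic enol sits next to the epoxide.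

Step 13
Reactants: 19 (5S)-4-hydroxy-3-{[(4-methoxyphenyl)methoxy]methyl}-5-{(2R,3S)-3-methyl-3-[(3Z)-4-methyl-6-(triethylsilyloxy)hex-3-en-1-yl]oxiran-2-yl}furan-2(5H)-one
Product: 20 (2S)-4-{[(4-methoxyphenyl)methoxy]methyl}-2-{(2R,3S)-3-methyl-3-[(3Z)-4-methyl-6-(triethylsilyloxy)hex-3-en-1-yl]oxiran-2-yl}-5-oxo-2,5-dihydrofuran-3-yl trifluoromethanesulfonate
Conditions: Tf2O (1.1 equiv), iPr2NEt, CH2Cl2, −78 °C
Reagents that add atoms: trifluoromethanesulfonic anhydride, O=S(=O)(OS(=O)(=O)C(F)(F)F)C(F)(F)F
Why: O-Sulfonylation of the tetronate at the C7 oxygen, the standard route to 4-triflyloxybutenolides. The hindered amine at −78 °C does not remove the γ-proton at C6.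

Step 14
Reactants: 20 (2S)-4-{[(4-methoxyphenyl)methoxy]methyl}-2-{(2R,3S)-3-methyl-3-[(3Z)-4-methyl-6-(triethylsilyloxy)hex-3-en-1-yl]oxiran-2-yl}-5-oxo-2,5-dihydrofuran-3-yl trifluoromethanesulfonate
Product: 21 (2S)-2-{(2R,3S)-3-[(3Z)-6-hydroxy-4-methylhex-3-en-1-yl]-3-methyloxiran-2-yl}-4-{[(4-methoxyphenyl)methoxy]methyl}-5-oxo-2,5-dihydrofuran-3-yl trifluoromethanesulfonate
Conditions: Et3N·3HF, THF, 0 °C → rt
Reagents that add atoms: none
Why: Fluoride cleavage of the primary silyl ether with a nearly neutral, non-nucleophilic reagent that spares the enol triflate and the epoxide. The C8 hydroxyl is too far from the C4–C5 epoxide to attack it.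

Step 15
Reactants: 21 (2S)-2-{(2R,3S)-3-[(3Z)-6-hydroxy-4-methylhex-3-en-1-yl]-3-methyloxiran-2-yl}-4-{[(4-methoxyphenyl)methoxy]methyl}-5-oxo-2,5-dihydrofuran-3-yl trifluoromethanesulfonate
Product: 22 (2S)-4-{[(4-methoxyphenyl)methoxy]methyl}-2-{(2R,3S)-3-methyl-3-[(3Z)-4-methyl-6-oxohex-3-en-1-yl]oxiran-2-yl}-5-oxo-2,5-dihydrofuran-3-yl trifluoromethanesulfonate
Conditions: Dess–Martin periodinane, NaHCO3, CH2Cl2, 0 °C; used crude
Reagents that add atoms: none
Why: Buffered periodinane oxidation turns the homoallylic alcohol into the β,γ-unsaturated aldehyde without amine base, so the double bond does not move into conjugation.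

Step 16
Reactants: 22 (2S)-4-{[(4-methoxyphenyl)methoxy]methyl}-2-{(2R,3S)-3-methyl-3-[(3Z)-4-methyl-6-oxohex-3-en-1-yl]oxiran-2-yl}-5-oxo-2,5-dihydrofuran-3-yl trifluoromethanesulfonate
Product: 23 (4S,5R,6R,8R)-4,5-epoxy-8-hydroxy-13-[(4-methoxyphenyl)methoxy]germacra-1(10)Z,7(11)-dien-12,6-olide
Conditions: CrCl2 (8 equiv), NiCl2 (cat.), DMSO/THF, rt, slow addition of 22 (final 0.002 M)
Reagents that add atoms: none
Why: Nozaki–Hiyama–Kishi reaction: zerovalent nickel, formed from NiCl2 by CrCl2, inserts into the C7–OTf bond, and transmetalation gives an alkenyl species of trivalent chromium that adds only to the aldehyde, forming C7–C8 and closing the ten-membered ring under high dilution. C8 becomes a stereocentre; the (8R) alcohol, with its oxygen on the lactone-oxygen face, is the one needed, and which epimer predominates is set by the conformation of the closing ring.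

Step 17
Reactants: 23 (4S,5R,6R,8R)-4,5-epoxy-8-hydroxy-13-[(4-methoxyphenyl)methoxy]germacra-1(10)Z,7(11)-dien-12,6-olide; 24 3-methylbut-2-enoyl chloride
Product: 25 (4S,5R,6R,8R)-4,5-epoxy-13-[(4-methoxyphenyl)methoxy]-8-(3-methylbut-2-enoyloxy)germacra-1(10)Z,7(11)-dien-12,6-olide
Conditions: 24, pyridine, CH2Cl2, 0 °C → rt
Reagents that add atoms: none
Why: Acylation of the secondary allylic alcohol. Pyridine is used in place of a trialkylamine so that the acid chloride does not form a vinylketene, which would give the deconjugated ester, and so that the C6–H is not removed.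

Step 18
Reactants: 25 (4S,5R,6R,8R)-4,5-epoxy-13-[(4-methoxyphenyl)methoxy]-8-(3-methylbut-2-enoyloxy)germacra-1(10)Z,7(11)-dien-12,6-olide
Product: 26 (1S,4S,5R,6R,8R,10R)-1,10:4,5-diepoxy-13-[(4-methoxyphenyl)methoxy]-8-(3-methylbut-2-enoyloxy)germacr-7(11)-en-12,6-olide
Conditions: mCPBA, NaHCO3, CH2Cl2, 0 °C
Reagents that add atoms: 3-chloroperoxybenzoic acid, OOC(=O)c1cccc(Cl)c1
Why: Prilezhaev epoxidation: the peracid reacts only with the electron-rich isolated trisubstituted alkene, the conjugated senecioate and butenolide alkenes being deactivated, and syn addition turns the Z-alkene into the cis-epoxide. Attack on the outer face of the ring alkene, away from the C8 ester and from the lactone and 4,5-epoxide oxygens that share its face, should give the (1S,10R) epoxide.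

Step 19
Reactants: 26 (1S,4S,5R,6R,8R,10R)-1,10:4,5-diepoxy-13-[(4-methoxyphenyl)methoxy]-8-(3-methylbut-2-enoyloxy)germacr-7(11)-en-12,6-olide
Product: 27 (1S,4S,5R,6R,8R,10R)-1,10:4,5-diepoxy-13-hydroxy-8-(3-methylbut-2-enoyloxy)germacr-7(11)-en-12,6-olide
Conditions: DDQ, CH2Cl2/pH 7 buffer, 0 °C → rt
Reagents that add atoms: none
Why: Oxidative cleavage of the 4-methoxybenzyl ether through its benzylic cation and hemiacetal at neutral pH, which leaves both epoxides, the esters and the lactone untouched.

Step 20
Reactants: 27 (1S,4S,5R,6R,8R,10R)-1,10:4,5-diepoxy-13-hydroxy-8-(3-methylbut-2-enoyloxy)germacr-7(11)-en-12,6-olide; 28 acetic anhydride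
Product: 29 (1S,4S,5R,6R,8R,10R)-13-acetoxy-1,10:4,5-diepoxy-8-(3-methylbut-2-enoyloxy)germacr-7(11)-en-12,6-olide (CNP0228323.1)
Conditions: 28, pyridine, CH2Cl2, 0 °C → rt
Reagents that add atoms: none
Why: Acetylation of the primary allylic alcohol. No nucleophilic acyl-transfer catalyst is added, because the product is an allylic acetate on a Michael acceptor and would be open to SN2′ displacement.

## Compound list

1 | (S)-linalool, (3S)-3,7-dimethylocta-1,6-dien-3-ol | C=C[C@@](C)(O)CCC=C(C)C | starting material
2 | (4S)-4-hydroxy-4-methylhex-5-enal | C=C[C@@](C)(O)CCC=O | intermediate (not isolated)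
3 | (4S)-4-methylhex-5-ene-1,4-diol | C=C[C@@](C)(O)CCCO | intermediate
4 | (3S)-3-methyl-6-(triethylsilyloxy)hex-1-en-3-ol | C=C[C@@](C)(O)CCCO[Si](CC)(CC)CC | intermediate
5 | methyl acrylate | C=CC(=O)OC | starting material
6 | methyl (2E,4S)-4-hydroxy-4-methyl-7-(triethylsilyloxy)hept-2-enoate | COC(=O)/C=C/[C@@](C)(O)CCCO[Si](CC)(CC)CC | intermediate
7 | methyl (2S,3S)-3-[(2S)-2-hydroxy-5-(triethylsilyloxy)pentan-2-yl]oxirane-2-carboxylate | CC[Si](CC)(CC)OCCC[C@](C)(O)[C@H]1O[C@@H]1C(=O)OC | intermediate
8 | methyl (2S)-2-hydroxy-2-{(2R,3S)-3-methyl-3-[3-(triethylsilyloxy)propyl]oxiran-2-yl}acetate | CC[Si](CC)(CC)OCCC[C@]1(C)O[C@@H]1[C@H](O)C(=O)OC | intermediate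
9 | 3-[(4-methoxyphenyl)methoxy]propanoic acid | COc1ccc(COCCC(=O)O)cc1 | starting material
10 | methyl (2S)-2-{3-[(4-methoxyphenyl)methoxy]propanoyloxy}-2-{(2R,3S)-3-methyl-3-[3-(triethylsilyloxy)propyl]oxiran-2-yl}acetate | CC[Si](CC)(CC)OCCC[C@]1(C)O[C@@H]1[C@H](OC(=O)CCOCc2ccc(OC)cc2)C(=O)OC | intermediate
11 | methyl (2S)-2-{3-[(4-methoxyphenyl)methoxy]propanoyloxy}-2-[(2R,3S)-3-methyl-3-(3-oxopropyl)oxiran-2-yl]acetate | O=CCC[C@]1(C)O[C@@H]1[C@H](OC(=O)CCOCc2ccc(OC)cc2)C(=O)OC | intermediate
12 | ethyl(triphenyl)phosphonium iodide | CC[P+](c1ccccc1)(c1ccccc1)c1ccccc1.[I-] | starting material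
13 | methyl (2S)-2-{(2R,3S)-3-[(3Z)-4-iodopent-3-en-1-yl]-3-methyloxiran-2-yl}-2-{3-[(4-methoxyphenyl)methoxy]propanoyloxy}acetate | C/C(I)=C/CC[C@]1(C)O[C@@H]1[C@H](OC(=O)CCOCc2ccc(OC)cc2)C(=O)OC | intermediate
14 | tributyl(ethenyl)stannane | C=C[Sn](CCCC)(CCCC)CCCC | starting material
15 | methyl (2S)-2-{3-[(4-methoxyphenyl)methoxy]propanoyloxy}-2-{(2R,3S)-3-methyl-3-[(3Z)-4-methylhexa-3,5-dien-1-yl]oxiran-2-yl}acetate | C=C/C(C)=C\CC[C@]1(C)O[C@@H]1[C@H](OC(=O)CCOCc2ccc(OC)cc2)C(=O)OC | intermediate
16 | methyl (2S)-2-{(2R,3S)-3-[(3Z)-6-(9-borabicyclo[3.3.1]nonan-9-yl)-4-methylhex-3-en-1-yl]-3-methyloxiran-2-yl}-2-{3-[(4-methoxyphenyl)methoxy]propanoyloxy}acetate | B1(CC/C(C)=C\CC[C@]3(C)O[C@@H]3[C@H](OC(=O)CCOCc4ccc(OC)cc4)C(=O)OC)C2CCCC1CCC2 | intermediate (not isolated)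
17 | methyl (2S)-2-{(2R,3S)-3-[(3Z)-6-hydroxy-4-methylhex-3-en-1-yl]-3-methyloxiran-2-yl}-2-{3-[(4-methoxyphenyl)methoxy]propanoyloxy}acetate | OCC/C(C)=C\CC[C@]1(C)O[C@@H]1[C@H](OC(=O)CCOCc2ccc(OC)cc2)C(=O)OC | intermediate
18 | methyl (2S)-2-{3-[(4-methoxyphenyl)methoxy]propanoyloxy}-2-{(2R,3S)-3-methyl-3-[(3Z)-4-methyl-6-(triethylsilyloxy)hex-3-en-1-yl]oxiran-2-yl}acetate | CC[Si](CC)(CC)OCC/C(C)=C\CC[C@]1(C)O[C@@H]1[C@H](OC(=O)CCOCc2ccc(OC)cc2)C(=O)OC | intermediate
19 | (5S)-4-hydroxy-3-{[(4-methoxyphenyl)methoxy]methyl}-5-{(2R,3S)-3-methyl-3-[(3Z)-4-methyl-6-(triethylsilyloxy)hex-3-en-1-yl]oxiran-2-yl}furan-2(5H)-one | CC[Si](CC)(CC)OCC/C(C)=C\CC[C@]1(C)O[C@@H]1[C@@H]1OC(=O)C(COCc2ccc(OC)cc2)=C1O | intermediate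
20 | (2S)-4-{[(4-methoxyphenyl)methoxy]methyl}-2-{(2R,3S)-3-methyl-3-[(3Z)-4-methyl-6-(triethylsilyloxy)hex-3-en-1-yl]oxiran-2-yl}-5-oxo-2,5-dihydrofuran-3-yl trifluoromethanesulfonate | CC[Si](CC)(CC)OCC/C(C)=C\CC[C@]1(C)O[C@@H]1[C@@H]1OC(=O)C(COCc2ccc(OC)cc2)=C1OS(=O)(=O)C(F)(F)F | intermediate
21 | (2S)-2-{(2R,3S)-3-[(3Z)-6-hydroxy-4-methylhex-3-en-1-yl]-3-methyloxiran-2-yl}-4-{[(4-methoxyphenyl)methoxy]methyl}-5-oxo-2,5-dihydrofuran-3-yl trifluoromethanesulfonate | OCC/C(C)=C\CC[C@]1(C)O[C@@H]1[C@@H]1OC(=O)C(COCc2ccc(OC)cc2)=C1OS(=O)(=O)C(F)(F)F | intermediate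
22 | (2S)-4-{[(4-methoxyphenyl)methoxy]methyl}-2-{(2R,3S)-3-methyl-3-[(3Z)-4-methyl-6-oxohex-3-en-1-yl]oxiran-2-yl}-5-oxo-2,5-dihydrofuran-3-yl trifluoromethanesulfonate | O=CC/C(C)=C\CC[C@]1(C)O[C@@H]1[C@@H]1OC(=O)C(COCc2ccc(OC)cc2)=C1OS(=O)(=O)C(F)(F)F | intermediate
23 | (4S,5R,6R,8R)-4,5-epoxy-8-hydroxy-13-[(4-methoxyphenyl)methoxy]germacra-1(10)Z,7(11)-dien-12,6-olide | COc1ccc(cc1)COCC1=C2[C@@H](OC1=O)[C@H]1O[C@@]1(C)CC/C=C(C)\C[C@H]2O | intermediate
24 | 3-methylbut-2-enoyl chloride | CC(C)=CC(=O)Cl | starting material
25 | (4S,5R,6R,8R)-4,5-epoxy-13-[(4-methoxyphenyl)methoxy]-8-(3-methylbut-2-enoyloxy)germacra-1(10)Z,7(11)-dien-12,6-olide | COc1ccc(cc1)COCC1=C2[C@@H](OC1=O)[C@H]1O[C@@]1(C)CC/C=C(C)\C[C@H]2OC(=O)C=C(C)C | intermediate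
26 | (1S,4S,5R,6R,8R,10R)-1,10:4,5-diepoxy-13-[(4-methoxyphenyl)methoxy]-8-(3-methylbut-2-enoyloxy)germacr-7(11)-en-12,6-olide | COc1ccc(cc1)COCC1=C2[C@@H](OC1=O)[C@H]1O[C@@]1(C)CC[C@@H]1O[C@]1(C)C[C@H]2OC(=O)C=C(C)C | intermediate
27 | (1S,4S,5R,6R,8R,10R)-1,10:4,5-diepoxy-13-hydroxy-8-(3-methylbut-2-enoyloxy)germacr-7(11)-en-12,6-olide | OCC1=C2[C@@H](OC1=O)[C@H]1O[C@@]1(C)CC[C@@H]1O[C@]1(C)C[C@H]2OC(=O)C=C(C)C | intermediate
28 | acetic anhydride | CC(=O)OC(C)=O | starting material
29 | (1S,4S,5R,6R,8R,10R)-13-acetoxy-1,10:4,5-diepoxy-8-(3-methylbut-2-enoyloxy)germacr-7(11)-en-12,6-olide | CC(=O)OCC1=C2[C@@H](OC1=O)[C@H]1O[C@@]1(C)CC[C@@H]1O[C@]1(C)C[C@H]2OC(=O)C=C(C)C | target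

## Step count and least certain steps

Total: 20 steps. Longest linear sequence: 20 steps, from 1 to 29; the other reactants (5, 9, 12, 14, 24, 28) are bought.

**Step 5 (key step).** The most likely problem is an equilibrium that does not go far enough, or slow loss of material while it is reached, because both alkoxides can attack the methyl ester of another molecule. The fallback traps the product alkoxide as it forms. Acid 9 is converted with 1,1'-carbonyldiimidazole into its imidazolide, 1-{3-[(4-methoxyphenyl)methoxy]propanoyl}imidazole F1. Ester 7 is deprotonated with NaH in THF at −40 °C and F1 is added; the unhindered C6 alkoxide is acylated much faster than the tertiary C4 alkoxide, so the equilibrating pair is drained towards the ester. This sets out from 7 and comes back at 10, merging steps 5 and 6.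

**Step 16.** The new carbinol may form with the wrong configuration or as a mixture, since facial selectivity depends only on the conformation in which the chain folds onto the butenolide. Oligomerisation is a matter of concentration and is handled by slow addition. The fallback accepts the epimer, (4S,5R,6R,8S)-4,5-epoxy-8-hydroxy-13-[(4-methoxyphenyl)methoxy]germacra-1(10)Z,7(11)-dien-12,6-olide F2, and corrects C8 while installing the ester: Mitsunobu reaction with 3-methylbut-2-enoic acid (PPh3, diisopropyl azodicarboxylate, toluene, 0 °C) gives the senecioate with inversion. This sets out from 22 and comes back at 25, replacing step 17.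

**Step 18.** The peracid may attack the other face of the ring alkene or give a mixture, because the accessible face is fixed by the ring conformation and cannot be overridden by a reagent once the ring exists. The fallback sets the epoxide before ring closure under reagent control. Alcohol 21 is epoxidised at its homoallylic alkene with VO(OiPr)3, a chiral bis-hydroxamic acid ligand and cumene hydroperoxide in toluene (hydroxyl-directed, the ligand enantiomer chosen for the 1S,10R sense). This gives (2S)-2-{(2R,3S)-3-[2-[(2S,3R)-3-(2-hydroxyethyl)-3-methyloxiran-2-yl]ethyl]-3-methyloxiran-2-yl}-4-{[(4-methoxyphenyl)methoxy]methyl}-5-oxo-2,5-dihydrofuran-3-yl trifluoromethanesulfonate F3. Buffered Dess–Martin oxidation gives the corresponding aldehyde, the 2-oxoethyl analogue F4, and CrCl2/NiCl2 ring closure as in step 16 gives (1S,4S,5R,6R,8R,10R)-1,10:4,5-diepoxy-8-hydroxy-13-[(4-methoxyphenyl)methoxy]germacr-7(11)-en-12,6-olide F5, which is acylated with 24 as in step 17. This sets out from 21 and comes back at 26.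

**Step 4.** The hindered enoate, with a quaternary γ-carbon and a free hydroxyl, may react slowly or with poor catalyst control. The fallback uses the Sharpless epoxidation of the allylic alcohol. Ester 6 is reduced with iBu2AlH (CH2Cl2, −78 °C) to (2E,4S)-4-methyl-7-(triethylsilyloxy)hept-2-ene-1,4-diol F6. Epoxidation with Ti(OiPr)4, D-(−)-diethyl tartrate and tBuOOH (CH2Cl2, −20 °C) gives (2S)-2-[(2S,3R)-3-(hydroxymethyl)oxiran-2-yl]-5-(triethylsilyloxy)pentan-2-ol F7. Oxidation with TEMPO/PhI(OAc)2 in buffered MeCN/water gives (2S,3S)-3-[(2S)-2-hydroxy-5-(triethylsilyloxy)pentan-2-yl]oxirane-2-carboxylic acid F8, and Me3SiCHN2 in MeOH gives the methyl ester. This sets out from 6 and comes back at 7.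

**Step 8.** The iodo-ylide olefination is capricious: conversion is often modest, Z selectivity incomplete and non-iodinated alkene can form. The fallback builds the same Z pattern in two couplings. Aldehyde 11 with CBr4/PPh3/Et3N (CH2Cl2, 0 °C) gives methyl (2S)-2-[(2R,3S)-3-(4,4-dibromobut-3-en-1-yl)-3-methyloxiran-2-yl]-2-{3-[(4-methoxyphenyl)methoxy]propanoyloxy}acetate F9. Trans-selective monomethylation with MeZnCl and PdCl2(DPEphos) in THF replaces the bromine trans to the chain and gives the (3Z)-4-bromopent-3-en-1-yl analogue of 13, F10. Stille coupling of F10 with 14 (Pd(PtBu3)2, CsF, dioxane) then gives the diene. This sets out from 11 and comes back at 15.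

## Further compounds

F1 | step 5 | 1-{3-[(4-methoxyphenyl)methoxy]propanoyl}imidazole | COc1ccc(COCCC(=O)n2ccnc2)cc1
F2 | step 16 | (4S,5R,6R,8S)-4,5-epoxy-8-hydroxy-13-[(4-methoxyphenyl)methoxy]germacra-1(10)Z,7(11)-dien-12,6-olide | COc1ccc(cc1)COCC1=C2[C@@H](OC1=O)[C@H]1O[C@@]1(C)CC/C=C(C)\C[C@@H]2O
F3 | step 18 | (2S)-2-{(2R,3S)-3-[2-[(2S,3R)-3-(2-hydroxyethyl)-3-methyloxiran-2-yl]ethyl]-3-methyloxiran-2-yl}-4-{[(4-methoxyphenyl)methoxy]methyl}-5-oxo-2,5-dihydrofuran-3-yl trifluoromethanesulfonate | OCC[C@@]1(C)O[C@H]1CC[C@]1(C)O[C@@H]1[C@@H]1OC(=O)C(COCc2ccc(OC)cc2)=C1OS(=O)(=O)C(F)(F)F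
F4 | step 18 | (2S)-4-{[(4-methoxyphenyl)methoxy]methyl}-2-{(2R,3S)-3-methyl-3-[2-[(2S,3R)-3-methyl-3-(2-oxoethyl)oxiran-2-yl]ethyl]oxiran-2-yl}-5-oxo-2,5-dihydrofuran-3-yl trifluoromethanesulfonate | O=CC[C@@]1(C)O[C@H]1CC[C@]1(C)O[C@@H]1[C@@H]1OC(=O)C(COCc2ccc(OC)cc2)=C1OS(=O)(=O)C(F)(F)F
F5 | step 18 | (1S,4S,5R,6R,8R,10R)-1,10:4,5-diepoxy-8-hydroxy-13-[(4-methoxyphenyl)methoxy]germacr-7(11)-en-12,6-olide | COc1ccc(cc1)COCC1=C2[C@@H](OC1=O)[C@H]1O[C@@]1(C)CC[C@@H]1O[C@]1(C)C[C@H]2O
F6 | step 4 | (2E,4S)-4-methyl-7-(triethylsilyloxy)hept-2-ene-1,4-diol | OC/C=C/[C@@](C)(O)CCCO[Si](CC)(CC)CC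
F7 | step 4 | (2S)-2-[(2S,3R)-3-(hydroxymethyl)oxiran-2-yl]-5-(triethylsilyloxy)pentan-2-ol | CC[Si](CC)(CC)OCCC[C@](C)(O)[C@H]1O[C@@H]1CO
F8 | step 4 | (2S,3S)-3-[(2S)-2-hydroxy-5-(triethylsilyloxy)pentan-2-yl]oxirane-2-carboxylic acid | CC[Si](CC)(CC)OCCC[C@](C)(O)[C@H]1O[C@@H]1C(=O)O
F9 | step 8 | methyl (2S)-2-[(2R,3S)-3-(4,4-dibromobut-3-en-1-yl)-3-methyloxiran-2-yl]-2-{3-[(4-methoxyphenyl)methoxy]propanoyloxy}acetate | BrC(Br)=CCC[C@]1(C)O[C@@H]1[C@H](OC(=O)CCOCc2ccc(OC)cc2)C(=O)OC
F10 | step 8 | methyl (2S)-2-{(2R,3S)-3-[(3Z)-4-bromopent-3-en-1-yl]-3-methyloxiran-2-yl}-2-{3-[(4-methoxyphenyl)methoxy]propanoyloxy}acetate | C/C(Br)=C/CC[C@]1(C)O[C@@H]1[C@H](OC(=O)CCOCc2ccc(OC)cc2)C(=O)OC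
A1 | alternative 1 | (2Z,6Z)-3,7-dimethyl-1-vinylcycloocta-2,6-dien-1-ol (racemic) | C=CC1(O)/C=C(C)\CC/C=C(C)\C1
A2 | alternative 1 | (2Z,6Z)-3,7-dimethylcyclodeca-2,6-dien-1-one | O=C1/C=C(C)\CC/C=C(C)\CCC1
A3 | alternative 2 | (2Z,6Z)-2,6-dimethylocta-2,6-diene-1,8-diol | OC/C(C)=C\CC/C(C)=C\CO
A4 | alternative 2 | bis-epoxy diol with C10, C1, C4 and C5 as in the target (10R,1S,4S,5R in germacrane numbering) | OC[C@@]1(C)O[C@H]1CC[C@]1(C)O[C@@H]1CO
A5 | alternative 3 | eleven-membered α-chlorosulfone (sulfonyl bridge between C4 and C5, chlorine on C5; C4 and C5 as mixtures) | C=C1[C@@H](O[Si](CC)(CC)CC)C(Cl)S(=O)(=O)C(C)CC[C@@H]2O[C@]2(C)C[C@H]1O[Si](C)(C)C(C)(C)C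
A6 | alternative 3 | (4Z)-cyclodecene with the C1–C10 epoxide, C7 methylene and C6, C8 silyl ethers | C=C1[C@@H](O[Si](CC)(CC)CC)/C=C(C)\CC[C@@H]2O[C@]2(C)C[C@H]1O[Si](C)(C)C(C)(C)C
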